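**Plan**
Cuts (atoms numbered as in the target SMILES, C1 to O28; ring A = C4, C5, C7, C26, O25, C24; ring B = O28, C10, C12, C13, C15, C17): O25–C26 and C5–C7 of ring A, C7–C8 of the macrocycle, C23–C24, C9–C10, C17–C18, and ring B itself. Ring B with its methyls C11 and C14 and with O16 is the oxidised form of a 3,5-dimethylfuran-2-yl carbinol (furan carbons C10, C12, C13, C15; carbinol carbon C17).
Forward order: furyl ketone from 2,4-dimethylfuran and a Roche ester iodide, C17 carbinol, anodic ring expansion to ring B, C9/C8 added at C10, C21 methyl ketone, aldol with a C24–C4–C5 aldehyde, beta-keto ester (C5, C7, C26), closure of the 13-membered ring at C7–C8, ring A last by lactonisation.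
Stereochemistry: C19 from the Roche ester; C17 by asymmetric transfer hydrogenation; C10 by addition to the ring B oxocarbenium ion anti to the C17 side chain; C13 by hydroxyl-directed hydrogenation; C15 by a bulky hydride; C4 by auxiliary-controlled alkylation; C24 by a chelation-controlled aldol addition.

Key step: step 7

Remark: the bromide-mediated electrolysis is assumed to oxidise only the furan; hemiketal 13 is carried on as its C10 anomeric mixture (major anomer drawn), and C7 of 40 and 41 is a mixture that vanishes on enolisation.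

Step 1
Reactants: 1 methyl (R)-3-hydroxy-2-methylpropanoate
Product: 2 methyl (R)-3-(tert-butyldimethylsilyloxy)-2-methylpropanoate
Conditions: TBSCl, imidazole, CH2Cl2, 0 °C to rt
Reagents that add atoms: tert-butyldimethylsilyl chloride, CC(C)(C)[Si](C)(C)Cl
Why: Silyl protection of the primary alcohol with TBSCl and imidazole is standard and leaves the C19 centre of the Roche ester untouched.

Step 2
Reactants: 2 silyl ether ester
Product: 3 (S)-3-(tert-butyldimethylsilyloxy)-2-methylpropan-1-ol
Conditions: i-Bu2AlH, CH2Cl2, −78 to 0 °C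
Reagents that add atoms: none
Why: Hydride reduction of the ester with i-Bu2AlH gives the primary alcohol (C18) without touching the silyl ether, and C19 is no longer alpha to a carbonyl group afterwards.

Step 3
Reactants: 3 alcohol
Product: 4 (R)-tert-butyl(3-iodo-2-methylpropoxy)dimethylsilane
Conditions: I2, PPh3, imidazole, CH2Cl2, 0 °C to rt
Reagents that add atoms: iodine, II
Why: The Appel-type iodination replaces the primary hydroxyl at C18 by SN2 displacement and does not involve C19.

Step 4
Reactants: 5 2,4-dimethylfuran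
Product: 7 N-methoxy-N,3,5-trimethylfuran-2-carboxamide, via furyllithium 6 (not isolated)
Conditions: n-BuLi, THF, 0 °C; then ClC(O)N(OMe)Me, −78 °C to rt
Reagents that add atoms: N-methoxy-N-methylcarbamoyl chloride, CON(C)C(Cl)=O
Why: n-BuLi metalates the only free alpha position of the furan (alpha-lithiation), and acylation of the furyllithium by the carbamoyl chloride gives the Weinreb amide, which carries the future C17 and does not add a second organolithium.

Step 5
Reactants: 4 iodide; 7 Weinreb amide
Product: 9 (S)-4-(tert-butyldimethylsilyloxy)-1-(3,5-dimethylfuran-2-yl)-3-methylbutan-1-one, via alkyllithium 8 (not isolated)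
Conditions: 4, t-BuLi (2 equiv), Et2O, −78 °C; then 7, −78 to 0 °C
Reagents that add atoms: none
Why: Lithium–iodine exchange gives the primary alkyllithium, whose addition to the amide stops at the chelated tetrahedral intermediate and gives the ketone on work-up (Weinreb ketone synthesis), forming C17–C18.

Step 6
Reactants: 9 furyl ketone
Product: 10 (1S,3S)-4-(tert-butyldimethylsilyloxy)-1-(3,5-dimethylfuran-2-yl)-3-methylbutan-1-ol
Conditions: RuCl(p-cymene)[(S,S)-TsDPEN] (cat.), HCO2H/Et3N (5:2), rt
Reagents that add atoms: none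
Why: Noyori asymmetric transfer hydrogenation of the 2-acylfuran sets C17 under catalyst control, the (S,S)-ligand being expected to give the (S)-carbinol as it does with aryl alkyl ketones, independently of the remote C19 centre.

Step 7
Reactants: 10 furyl carbinol
Product: 13 ring B hemiketal (2S,6R)-2-[(S)-3-(tert-butyldimethylsilyloxy)-2-methylpropyl]-6-hydroxy-4,6-dimethyl-2H-pyran-3(6H)-one, via dimethoxydihydrofuran 11 (not isolated), via cis-enedione 12 (not isolated)
Conditions: undivided cell, graphite anode, steel cathode, NaBr, MeOH, −10 °C, constant current (ca. 2.2 F/mol); then 0.1 M aq. HCl, THF, 0 °C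
Reagents that add atoms: water, O
Why: Bromide is oxidised at the anode to an electrophilic bromine species that attacks the electron-rich trisubstituted furan, methanol traps the cation at both alpha carbons (two electrons removed overall) to give the 2,5-dimethoxy-2,5-dihydrofuran 11, and dilute acid hydrolyses both ketal carbons to the cis-enedione 12, whose C17 hydroxyl adds to the C10 ketone. The closest known reaction is the Achmatowicz rearrangement of furyl carbinols in its anodic methoxylation–hydrolysis form. Ring B closes by a 6-exo-trig hemiketalisation (O28–C10). The only new stereocentre, C10, is a hemiketal that should equilibrate towards the anomer with axial hydroxyl (anomeric effect) and is reset in step 8, while C17 and C19 are not involved. The step needs chemoselectivity only: the mediated oxidation runs at the low potential of bromide, which should spare the secondary carbinol and the silyl ether, and the bis-ketal 11 hydrolyses in acid mild enough to keep the primary silyl ether.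

Step 8
Reactants: 13 ring B hemiketal
Product: 14 methyl 2-[(2S,6S)-6-[(S)-3-(tert-butyldimethylsilyloxy)-2-methylpropyl]-2,4-dimethyl-5-oxo-5,6-dihydro-2H-pyran-2-yl]acetate
Conditions: CH2=C(OMe)OTBS, BF3·OEt2, CH2Cl2, −78 to −40 °C
Reagents that add atoms: 1-(tert-butyldimethylsilyloxy)-1-methoxyethene, COC(=C)O[Si](C)(C)C(C)(C)C
Why: BF3·OEt2 ionises the tertiary hemiketal to the ring B oxocarbenium ion and the silyl ketene acetal adds at C10 (Mukaiyama-type C-glycosylation) on the face opposite the C17 side chain, which sets the quaternary centre with C9 trans to C18 and brings in C9 and C8.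

Step 9
Reactants: 14 enone ester
Product: 15 methyl 2-[(2S,5R,6S)-6-[(S)-3-(tert-butyldimethylsilyloxy)-2-methylpropyl]-5-hydroxy-2,4-dimethyl-5,6-dihydro-2H-pyran-2-yl]acetate
Conditions: NaBH4, CeCl3·7H2O, MeOH, −78 °C
Reagents that add atoms: none
Why: Luche reduction gives 1,2-reduction of the enone with hydride adding anti to the pseudo-axial C9 chain, so that the C15 hydroxyl comes out trans to the C17 side chain, a temporary configuration that directs step 10 and is inverted in steps 11 and 12.

Step 10
Reactants: 15 allylic alcohol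
Product: 16 methyl 2-[(2R,4S,5R,6S)-6-[(S)-3-(tert-butyldimethylsilyloxy)-2-methylpropyl]-5-hydroxy-2,4-dimethyloxan-2-yl]acetate
Conditions: [Ir(cod)(PCy3)(py)]PF6 (cat.), H2 (1 atm), CH2Cl2, rt
Reagents that add atoms: none
Why: Hydroxyl-directed hydrogenation with the cationic iridium catalyst delivers hydrogen to the trisubstituted alkene from the face of the C15 hydroxyl, which places H13 cis to that hydroxyl and the C14 methyl equatorial and cis to the C17 side chain without any enolisable intermediate.

Step 11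
Reactants: 16 alcohol
Product: 17 methyl 2-[(2R,4S,6S)-6-[(S)-3-(tert-butyldimethylsilyloxy)-2-methylpropyl]-2,4-dimethyl-5-oxooxan-2-yl]acetate
Conditions: Dess–Martin periodinane, NaHCO3, CH2Cl2, 0 °C to rt
Reagents that add atoms: none
Why: Dess–Martin oxidation returns the C15 ketone under buffered, non-enolising conditions, so the epimerisable centres C13 and C17 are kept.

Step 12
Reactants: 17 ketone
Product: 19 diol (2S,3S,4S,6R)-2-[(S)-3-(tert-butyldimethylsilyloxy)-2-methylpropyl]-6-(2-hydroxyethyl)-4,6-dimethyloxan-3-ol, via hydroxy ester 18 (not isolated)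
Conditions: LiBH(s-Bu)3, THF, −78 °C; then LiBH4, MeOH, 0 °C to rt
Reagents that add atoms: none
Why: The bulky hydride LiBH(s-Bu)3 attacks the ketone from the equatorial direction between its two equatorial neighbours and gives the axial C15 alcohol, and LiBH4 added to the same flask reduces the methyl ester to the C8 primary alcohol (ester reduction).

Step 13
Reactants: 19 diol
Product: 20 (2S,3S,4S,6R)-2-[(S)-3-(tert-butyldimethylsilyloxy)-2-methylpropyl]-6-(2-chloroethyl)-4,6-dimethyloxan-3-ol
Conditions: PPh3, N-chlorosuccinimide, CH2Cl2, −20 to 0 °C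
Reagents that add atoms: N-chlorosuccinimide, O=C1CCC(=O)N1Cl
Why: The Appel-type chlorination is selective for the primary alcohol over the hindered axial secondary one and turns C8 into a chloride that is inert in the following steps and is activated as the iodide in step 29.

Step 14
Reactants: 20 chloro alcohol
Product: 21 (2S,3S,4S,6R)-3-(tert-butyldimethylsilyloxy)-2-[(S)-3-(tert-butyldimethylsilyloxy)-2-methylpropyl]-6-(2-chloroethyl)-4,6-dimethyloxane
Conditions: TBSOTf, 2,6-lutidine, CH2Cl2, 0 °C
Reagents that add atoms: tert-butyldimethylsilyl triflate, CC(C)(C)[Si](C)(C)OS(=O)(=O)C(F)(F)F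
Why: The silyl triflate with 2,6-lutidine silylates even the hindered axial C15 hydroxyl (silyl protection).

Step 15
Reactants: 21 bis-silyl ether
Product: 22 (S)-3-[(2S,3S,4S,6R)-3-(tert-butyldimethylsilyloxy)-6-(2-chloroethyl)-4,6-dimethyloxan-2-yl]-2-methylpropan-1-ol
Conditions: HF·pyridine, pyridine, THF, 0 °C
Reagents that add atoms: none
Why: Buffered HF·pyridine cleaves the unhindered primary silyl ether much faster than the axial secondary one (selective desilylation).

Step 16
Reactants: 22 primary alcohol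
Product: 23 (S)-3-[(2S,3S,4S,6R)-3-(tert-butyldimethylsilyloxy)-6-(2-chloroethyl)-4,6-dimethyloxan-2-yl]-2-methylpropanoic acid
Conditions: TEMPO (cat.), PhI(OAc)2, MeCN/H2O, rt
Reagents that add atoms: water, O
Why: The TEMPO/PhI(OAc)2 oxidation in aqueous acetonitrile takes the primary alcohol through the aldehyde hydrate to the acid under near-neutral conditions that keep the alpha centre C19.

Step 17
Reactants: 23 acid
Product: 24 (S)-4-[(2S,3S,4S,6R)-3-(tert-butyldimethylsilyloxy)-6-(2-chloroethyl)-4,6-dimethyloxan-2-yl]-3-methylbutan-2-one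
Conditions: MeLi (2.5 equiv), Et2O, −78 to 0 °C; aq. NH4Cl
Reagents that add atoms: methyllithium, [Li]C
Why: Addition of methyllithium to the lithium carboxylate stops at the geminal dialkoxide, which gives the methyl ketone on hydrolysis (ketone synthesis from a carboxylic acid) and brings in C23.

Step 18
Reactants: 24 methyl ketone
Product: 25 trimethylsilyl enol ether of 24 (C21=C23; 2-silyloxybut-1-ene terminus)
Conditions: LiN(SiMe3)2, Me3SiCl, Et3N, THF, −78 °C
Reagents that add atoms: chlorotrimethylsilane, C[Si](C)(C)Cl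
Why: Kinetic deprotonation in the presence of the silyl chloride takes place at the methyl group and not at the tertiary C19, so the terminal silyl enol ether forms with C19 intact (kinetic enol silane formation).

Step 19
Reactants: 26 (R)-4-benzyloxazolidin-2-one; 27 pentanoyl chloride
Product: 28 (R)-4-benzyl-3-pentanoyloxazolidin-2-one
Conditions: Et3N, DMAP (cat.), CH2Cl2, 0 °C to rt
Reagents that add atoms: none
Why: N-Acylation of the oxazolidinone by the acid chloride under amine/DMAP catalysis gives the imide needed for the auxiliary-controlled alkylation.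

Step 20
Reactants: 28 imide
Product: 30 (R)-4-benzyl-3-[(S)-2-(benzyloxymethyl)pentanoyl]oxazolidin-2-one, via titanium enolate 29 (not isolated)
Conditions: TiCl4, i-Pr2NEt, CH2Cl2, 0 °C; then BnOCH2Cl, 0 °C
Reagents that add atoms: benzyl chloromethyl ether, ClCOCc1ccccc1
Why: The chelated chlorotitanium (Z)-enolate is alkylated on the face opposite the benzyl group of the auxiliary (Evans alkylation), which sets C4 and adds C5 as its benzyl ether.

Step 21
Reactants: 30 alkylated imide
Product: 31 (R)-2-(benzyloxymethyl)pentan-1-ol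
Conditions: LiBH4, MeOH, THF, 0 °C
Reagents that add atoms: none
Why: LiBH4 reduces the exocyclic imide carbonyl to the primary alcohol and releases the auxiliary (reductive auxiliary cleavage) without epimerising C4.

Step 22
Reactants: 31 alcohol
Product: 32 (S)-2-(benzyloxymethyl)pentanal
Conditions: Dess–Martin periodinane, NaHCO3, CH2Cl2, 0 °C
Reagents that add atoms: none
Why: Dess–Martin oxidation gives the alpha-branched aldehyde (the future C24) under neutral conditions, and it is used at once to avoid epimerisation at C4.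

Step 23
Reactants: 25 silyl enol ether; 32 aldehyde
Product: 33 aldol adduct (2S,5R,6S)-6-(benzyloxymethyl)-1-[(2S,3S,4S,6R)-3-(tert-butyldimethylsilyloxy)-6-(2-chloroethyl)-4,6-dimethyloxan-2-yl]-5-hydroxy-2-methylnonan-3-one
Conditions: Me2AlCl (2.5 equiv), CH2Cl2, −78 °C
Reagents that add atoms: none
Why: Me2AlCl chelates the aldehyde oxygen and the benzyloxy group, and the enol silane adds to the chelate on the face opposite the propyl group (chelation-controlled Mukaiyama aldol), which forms C23–C24 and sets C24 anti to C4.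

Step 24
Reactants: 33 aldol adduct
Product: 34 C24 triethylsilyl ether of 33
Conditions: Et3SiOTf, 2,6-lutidine, CH2Cl2, −78 °C
Reagents that add atoms: triethylsilyl triflate, CC[Si](CC)(CC)OS(=O)(=O)C(F)(F)F
Why: Low-temperature silylation of the beta-hydroxy ketone (silyl protection) avoids retro-aldol and elimination and keeps the C24 oxygen from lactonising before step 30.

Step 25
Reactants: 34 silyl ether ketone
Product: 35 C21 1,3-dioxolane of 34
Conditions: Me3SiOCH2CH2OSiMe3, Me3SiOTf (cat.), CH2Cl2, −78 to −20 °C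
Reagents that add atoms: 1,2-bis(trimethylsilyloxy)ethane, C[Si](C)(C)OCCO[Si](C)(C)C
Why: Noyori ketalisation masks the C21 ketone at low temperature, which removes its acidic alpha hydrogens (C19, C23) and its electrophilicity towards the C7 carbanion before the base-mediated ring closure of step 29.

Step 26
Reactants: 35 benzyl ether
Product: 36 C5 primary alcohol (benzyl removed from 35)
Conditions: H2 (1 atm), Pd(OH)2/C, EtOAc, rt
Reagents that add atoms: none
Why: Hydrogenolysis cleaves only the benzyl ether, since the silyl ethers, the dioxolane and the primary chloride are stable over the palladium catalyst in ethyl acetate.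

Step 27
Reactants: 36 primary alcohol
Product: 37 C5 aldehyde
Conditions: Dess–Martin periodinane, NaHCO3, CH2Cl2, 0 °C
Reagents that add atoms: none
Why: Buffered Dess–Martin oxidation gives the aldehyde without epimerising the alpha centre C4 or eliminating the beta silyloxy group.

Step 28
Reactants: 37 aldehyde
Product: 38 tert-butyl beta-keto ester (C26 ester; C7 methylene; C5 ketone; C8 chloride)
Conditions: N2CHCO2t-Bu, SnCl2 (cat.), CH2Cl2, rt
Reagents that add atoms: tert-butyl diazoacetate, CC(C)(C)OC(=O)C=[N+]=[N-]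
Why: The Roskamp reaction (addition of the diazo ester to the Lewis-acid-activated aldehyde, 1,2-hydride shift and loss of N2) gives the beta-keto ester directly and adds C7 and C26 without base.

Step 29
Reactants: 38 chloro beta-keto ester
Product: 40 macrocyclic beta-keto ester (C7–C8 closed; 13-membered carbocycle counted through O28), via iodide 39 (not isolated)
Conditions: Cs2CO3, NaI, MeCN, 70 °C, slow addition to ca. 1 mM
Reagents that add atoms: none
Why: Finkelstein exchange gives the primary iodide in the flask and the caesium enolate of the beta-keto ester is C-alkylated by it under high dilution (intramolecular acetoacetic ester alkylation), the only acidic site being C7 now that C21 is masked.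

Step 30
Reactants: 40 macrocycle
Product: 42 target, via deprotected keto ester 41 (not isolated)
Conditions: CF3CO2H/CH2Cl2/H2O (10:10:1), 0 °C to rt
Reagents that add atoms: water, O
Why: Aqueous trifluoroacetic acid removes both silyl ethers and the dioxolane and cleaves the tert-butyl ester, and the freed C24 hydroxyl acylates at C26 in a 6-exo-trig lactonisation that closes ring A, which rests as the C5 enol.

**Compound list**
1 | methyl (R)-3-hydroxy-2-methylpropanoate (Roche ester) | COC(=O)[C@H](C)CO | starting material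
2 | methyl (R)-3-(tert-butyldimethylsilyloxy)-2-methylpropanoate | COC(=O)[C@H](C)CO[Si](C)(C)C(C)(C)C | intermediate
3 | (S)-3-(tert-butyldimethylsilyloxy)-2-methylpropan-1-ol | OC[C@H](C)CO[Si](C)(C)C(C)(C)C | intermediate
4 | (R)-tert-butyl(3-iodo-2-methylpropoxy)dimethylsilane | IC[C@H](C)CO[Si](C)(C)C(C)(C)C | intermediate
5 | 2,4-dimethylfuran | Cc1cc(C)co1 | starting material
6 | (3,5-dimethylfuran-2-yl)lithium, formed in the flask | [Li]c1oc(C)cc1C | intermediate
7 | N-methoxy-N,3,5-trimethylfuran-2-carboxamide | CON(C)C(=O)c1oc(C)cc1C | intermediate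
8 | [(S)-3-(tert-butyldimethylsilyloxy)-2-methylpropyl]lithium, formed in the flask | [Li]C[C@H](C)CO[Si](C)(C)C(C)(C)C | intermediate
9 | (S)-4-(tert-butyldimethylsilyloxy)-1-(3,5-dimethylfuran-2-yl)-3-methylbutan-1-one | Cc1cc(C)c(o1)C(=O)C[C@H](C)CO[Si](C)(C)C(C)(C)C | intermediate
10 | (1S,3S)-4-(tert-butyldimethylsilyloxy)-1-(3,5-dimethylfuran-2-yl)-3-methylbutan-1-ol (C17 S, C19 S) | Cc1cc(C)c(o1)[C@@H](O)C[C@H](C)CO[Si](C)(C)C(C)(C)C | intermediate
11 | 2,5-dimethoxy-3,5-dimethyl-2,5-dihydrofuran-2-yl carbinol from 10 (both ketal carbons as mixtures), formed in the flask | COC1(C)C=C(C)C(OC)([C@@H](O)C[C@H](C)CO[Si](C)(C)C(C)(C)C)O1 | intermediate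
12 | (3Z,6S,8S)-9-(tert-butyldimethylsilyloxy)-6-hydroxy-4,8-dimethylnon-3-ene-2,5-dione, formed in the flask | CC(=O)/C=C(/C)C(=O)[C@@H](O)C[C@H](C)CO[Si](C)(C)C(C)(C)C | intermediate
13 | (2S,6R)-2-[(S)-3-(tert-butyldimethylsilyloxy)-2-methylpropyl]-6-hydroxy-4,6-dimethyl-2H-pyran-3(6H)-one (C10 anomer with axial hydroxyl) | O[C@@]1(C)C=C(C)C(=O)[C@H](C[C@H](C)CO[Si](C)(C)C(C)(C)C)O1 | intermediate
14 | methyl 2-[(2S,6S)-6-[(S)-3-(tert-butyldimethylsilyloxy)-2-methylpropyl]-2,4-dimethyl-5-oxo-5,6-dihydro-2H-pyran-2-yl]acetate | COC(=O)C[C@@]1(C)C=C(C)C(=O)[C@H](C[C@H](C)CO[Si](C)(C)C(C)(C)C)O1 | intermediate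
15 | methyl 2-[(2S,5R,6S)-6-[(S)-3-(tert-butyldimethylsilyloxy)-2-methylpropyl]-5-hydroxy-2,4-dimethyl-5,6-dihydro-2H-pyran-2-yl]acetate | COC(=O)C[C@@]1(C)C=C(C)[C@@H](O)[C@H](C[C@H](C)CO[Si](C)(C)C(C)(C)C)O1 | intermediate
16 | methyl 2-[(2R,4S,5R,6S)-6-[(S)-3-(tert-butyldimethylsilyloxy)-2-methylpropyl]-5-hydroxy-2,4-dimethyloxan-2-yl]acetate | COC(=O)C[C@@]1(C)C[C@H](C)[C@@H](O)[C@H](C[C@H](C)CO[Si](C)(C)C(C)(C)C)O1 | intermediate
17 | methyl 2-[(2R,4S,6S)-6-[(S)-3-(tert-butyldimethylsilyloxy)-2-methylpropyl]-2,4-dimethyl-5-oxooxan-2-yl]acetate | COC(=O)C[C@@]1(C)C[C@H](C)C(=O)[C@H](C[C@H](C)CO[Si](C)(C)C(C)(C)C)O1 | intermediate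
18 | methyl 2-[(2R,4S,5S,6S)-6-[(S)-3-(tert-butyldimethylsilyloxy)-2-methylpropyl]-5-hydroxy-2,4-dimethyloxan-2-yl]acetate, formed in the flask | COC(=O)C[C@@]1(C)C[C@H](C)[C@H](O)[C@H](C[C@H](C)CO[Si](C)(C)C(C)(C)C)O1 | intermediate
19 | (2S,3S,4S,6R)-2-[(S)-3-(tert-butyldimethylsilyloxy)-2-methylpropyl]-6-(2-hydroxyethyl)-4,6-dimethyloxan-3-ol | OCC[C@@]1(C)C[C@H](C)[C@H](O)[C@H](C[C@H](C)CO[Si](C)(C)C(C)(C)C)O1 | intermediate
20 | (2S,3S,4S,6R)-2-[(S)-3-(tert-butyldimethylsilyloxy)-2-methylpropyl]-6-(2-chloroethyl)-4,6-dimethyloxan-3-ol | ClCC[C@@]1(C)C[C@H](C)[C@H](O)[C@H](C[C@H](C)CO[Si](C)(C)C(C)(C)C)O1 | intermediate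
21 | (2S,3S,4S,6R)-3-(tert-butyldimethylsilyloxy)-2-[(S)-3-(tert-butyldimethylsilyloxy)-2-methylpropyl]-6-(2-chloroethyl)-4,6-dimethyloxane | ClCC[C@@]1(C)C[C@H](C)[C@H](O[Si](C)(C)C(C)(C)C)[C@H](C[C@H](C)CO[Si](C)(C)C(C)(C)C)O1 | intermediate
22 | (S)-3-[(2S,3S,4S,6R)-3-(tert-butyldimethylsilyloxy)-6-(2-chloroethyl)-4,6-dimethyloxan-2-yl]-2-methylpropan-1-ol | ClCC[C@@]1(C)C[C@H](C)[C@H](O[Si](C)(C)C(C)(C)C)[C@H](C[C@H](C)CO)O1 | intermediate
23 | (S)-3-[(2S,3S,4S,6R)-3-(tert-butyldimethylsilyloxy)-6-(2-chloroethyl)-4,6-dimethyloxan-2-yl]-2-methylpropanoic acid | ClCC[C@@]1(C)C[C@H](C)[C@H](O[Si](C)(C)C(C)(C)C)[C@H](C[C@H](C)C(O)=O)O1 | intermediate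
24 | (S)-4-[(2S,3S,4S,6R)-3-(tert-butyldimethylsilyloxy)-6-(2-chloroethyl)-4,6-dimethyloxan-2-yl]-3-methylbutan-2-one | ClCC[C@@]1(C)C[C@H](C)[C@H](O[Si](C)(C)C(C)(C)C)[C@H](C[C@H](C)C(C)=O)O1 | intermediate
25 | trimethylsilyl enol ether of 24 (C21=C23) | ClCC[C@@]1(C)C[C@H](C)[C@H](O[Si](C)(C)C(C)(C)C)[C@H](C[C@H](C)C(=C)O[Si](C)(C)C)O1 | intermediate
26 | (R)-4-benzyloxazolidin-2-one | O=C1N[C@H](Cc2ccccc2)CO1 | starting material
27 | pentanoyl chloride | CCCCC(Cl)=O | starting material
28 | (R)-4-benzyl-3-pentanoyloxazolidin-2-one | CCCCC(=O)N1[C@H](Cc2ccccc2)COC1=O | intermediate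
29 | trichlorotitanium (Z)-enolate of 28, formed in the flask | CCC/C=C(\O[Ti](Cl)(Cl)Cl)N1[C@H](Cc2ccccc2)COC1=O | intermediate
30 | (R)-4-benzyl-3-[(S)-2-(benzyloxymethyl)pentanoyl]oxazolidin-2-one | CCC[C@@H](COCc1ccccc1)C(=O)N1[C@H](Cc2ccccc2)COC1=O | intermediate
31 | (R)-2-(benzyloxymethyl)pentan-1-ol | CCC[C@H](CO)COCc1ccccc1 | intermediate
32 | (S)-2-(benzyloxymethyl)pentanal | CCC[C@H](C=O)COCc1ccccc1 | intermediate
33 | aldol adduct (2S,5R,6S)-6-(benzyloxymethyl)-1-[(2S,3S,4S,6R)-3-(tert-butyldimethylsilyloxy)-6-(2-chloroethyl)-4,6-dimethyloxan-2-yl]-5-hydroxy-2-methylnonan-3-one (target numbering: C4 S, C10 R, C13 S, C15 S, C17 S, C19 S, C24 R) | ClCC[C@@]1(C)C[C@H](C)[C@H](O[Si](C)(C)C(C)(C)C)[C@H](C[C@H](C)C(=O)C[C@@H](O)[C@@H](CCC)COCc2ccccc2)O1 | intermediate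
34 | C24 triethylsilyl ether of 33 | ClCC[C@@]1(C)C[C@H](C)[C@H](O[Si](C)(C)C(C)(C)C)[C@H](C[C@H](C)C(=O)C[C@@H](O[Si](CC)(CC)CC)[C@@H](CCC)COCc2ccccc2)O1 | intermediate
35 | C21 1,3-dioxolane of 34 | ClCC[C@@]1(C)C[C@H](C)[C@H](O[Si](C)(C)C(C)(C)C)[C@H](C[C@H](C)C2(C[C@@H](O[Si](CC)(CC)CC)[C@@H](CCC)COCc3ccccc3)OCCO2)O1 | intermediate
36 | C5 primary alcohol (35 without benzyl) | ClCC[C@@]1(C)C[C@H](C)[C@H](O[Si](C)(C)C(C)(C)C)[C@H](C[C@H](C)C2(C[C@@H](O[Si](CC)(CC)CC)[C@@H](CCC)CO)OCCO2)O1 | intermediate
37 | C5 aldehyde (C4 R, C24 R) | ClCC[C@@]1(C)C[C@H](C)[C@H](O[Si](C)(C)C(C)(C)C)[C@H](C[C@H](C)C2(C[C@@H](O[Si](CC)(CC)CC)[C@@H](CCC)C=O)OCCO2)O1 | intermediate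
38 | tert-butyl beta-keto ester (C26 tert-butyl ester, C7 methylene, C5 ketone, C8 chloride, C21 dioxolane, C24 OTES, C15 OTBS) | ClCC[C@@]1(C)C[C@H](C)[C@H](O[Si](C)(C)C(C)(C)C)[C@H](C[C@H](C)C2(C[C@@H](O[Si](CC)(CC)CC)[C@@H](CCC)C(=O)CC(=O)OC(C)(C)C)OCCO2)O1 | intermediate
39 | C8 iodide corresponding to 38, formed in the flask | ICC[C@@]1(C)C[C@H](C)[C@H](O[Si](C)(C)C(C)(C)C)[C@H](C[C@H](C)C2(C[C@@H](O[Si](CC)(CC)CC)[C@@H](CCC)C(=O)CC(=O)OC(C)(C)C)OCCO2)O1 | intermediate
40 | macrocyclic beta-keto ester, C7–C8 closed (C4 R, C10 S, C13 S, C15 S, C17 S, C19 S, C24 R; C7 mixture) | CCC[C@H]1C(=O)C(C(=O)OC(C)(C)C)CC[C@@]2(C)C[C@H](C)[C@H](O[Si](C)(C)C(C)(C)C)[C@H](C[C@H](C)C3(C[C@H]1O[Si](CC)(CC)CC)OCCO3)O2 | intermediate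
41 | macrocyclic delta-hydroxy beta-keto tert-butyl ester with free C15 and C24 hydroxyls and C21 ketone, formed in the flask | CCC[C@H]1C(=O)C(C(=O)OC(C)(C)C)CC[C@@]2(C)C[C@H](C)[C@H](O)[C@H](C[C@H](C)C(=O)C[C@H]1O)O2 | intermediate
42 | target (4R,10S,13S,15S,17S,19S,24R in the numbering used here) | CCC[C@H]1C(O)=C2CC[C@@]3(C)C[C@H](C)[C@H](O)[C@H](C[C@H](C)C(=O)C[C@H]1OC2=O)O3 | target

**Step count**
Total: 30 steps. Longest linear sequence: 25 steps (steps 1–3, 5–18 and 23–30, from the Roche ester 1).

**Steps most likely to fail**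

1. Step 29 (ring closure at C7–C8). Intermolecular alkylation to oligomers and O-alkylation of the enolate may outrun the slow formation of the 13-membered ring, and the hot carbonate may slowly degrade the substrate. The fallback sets out from 38 and closes the same bond by condensation and reduction instead of SN2 displacement. The chloride is exchanged for iodide (NaI, acetone; compound 39) and oxidised with Me3NO in DMSO (Ganem oxidation) to the C8 aldehyde beta-keto ester F1. Under high dilution with piperidinium acetate and Hantzsch ester, the beta-keto ester condenses with the aldehyde (intramolecular Knoevenagel condensation) and the alkylidene is reduced in the flask by hydride transfer. This gives 40, where the route resumes at step 30.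

2. Step 30 (global deprotection and lactonisation). Loss of the tert-butyl group may lead to decarboxylation of the beta-keto acid, or acid may dehydrate the freed beta-hydroxy ketone, before ring A closes; the hindered C15 silyl ether may also come off only slowly. The fallback sets out from 40 and separates the events. HF·pyridine buffered with pyridine in THF removes both silyl ethers and gives the dihydroxy dioxolane beta-keto ester F2. Heating in toluene at 110 °C expels tert-butanol to an acylketene that is trapped by the C24 hydroxyl, a neutral lactonisation that gives the dioxolane-protected lactone F3. Pyridinium p-toluenesulfonate in wet acetone then frees the C21 ketone and gives 42.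

3. Step 8 (C9–C10 bond at the quaternary centre). The tertiary oxocarbenium ion may lose a proton to an enol ether, or the basic ketene acetal may add in a conjugate sense to the enone or with poor facial selectivity. The fallback sets out from 13 and brings in the two carbons as a masked unit. Allyltrimethylsilane and BF3·OEt2 (Sakurai-type allylation, again anti to the C17 side chain) give the C10 allyl enone F4. OsO4 (cat.)/NaIO4 with 2,6-lutidine cleaves only the terminal alkene to the aldehyde F5. NaClO2/NaH2PO4 with 2-methyl-2-butene gives the carboxylic acid F6, and Me3SiCHN2 in MeOH/toluene gives the methyl ester 14, where the route resumes at step 9.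

**Further compounds**
F1 | step 29 | C8 aldehyde beta-keto ester (38 with CHO in place of CH2Cl) | O=CC[C@@]1(C)C[C@H](C)[C@H](O[Si](C)(C)C(C)(C)C)[C@H](C[C@H](C)C2(C[C@@H](O[Si](CC)(CC)CC)[C@@H](CCC)C(=O)CC(=O)OC(C)(C)C)OCCO2)O1
F2 | step 30 | dihydroxy dioxolane beta-keto ester (40 without the two silyl groups) | CCC[C@H]1C(=O)C(C(=O)OC(C)(C)C)CC[C@@]2(C)C[C@H](C)[C@H](O)[C@H](C[C@H](C)C3(C[C@H]1O)OCCO3)O2
F3 | step 30 | dioxolane-protected lactone (42 with C21 as 1,3-dioxolane) | CCC[C@H]1C(O)=C2CC[C@@]3(C)C[C@H](C)[C@H](O)[C@H](C[C@H](C)C4(C[C@H]1OC2=O)OCCO4)O3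
F4 | step 8 | (2S,6S)-6-allyl-2-[(S)-3-(tert-butyldimethylsilyloxy)-2-methylpropyl]-4,6-dimethyl-2H-pyran-3(6H)-one | C=CC[C@@]1(C)C=C(C)C(=O)[C@H](C[C@H](C)CO[Si](C)(C)C(C)(C)C)O1
F5 | step 8 | 2-[(2S,6S)-6-[(S)-3-(tert-butyldimethylsilyloxy)-2-methylpropyl]-2,4-dimethyl-5-oxo-5,6-dihydro-2H-pyran-2-yl]acetaldehyde | O=CC[C@@]1(C)C=C(C)C(=O)[C@H](C[C@H](C)CO[Si](C)(C)C(C)(C)C)O1
F6 | step 8 | 2-[(2S,6S)-6-[(S)-3-(tert-butyldimethylsilyloxy)-2-methylpropyl]-2,4-dimethyl-5-oxo-5,6-dihydro-2H-pyran-2-yl]acetic acid | OC(=O)C[C@@]1(C)C=C(C)C(=O)[C@H](C[C@H](C)CO[Si](C)(C)C(C)(C)C)O1
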